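Readings and results stem from a simulated flask with constants of no real substance; scatter was added.

At late times the two earlier runs stand still: starting complex at noon reads 49.0% at 1.04 d and 48.4% at 12.0 d, a step of 0.6 percentage points against a scatter of 0.3 points. I therefore treat the asked time in this flask as the same plateau.

the same everywhere: starting complex 0.20 M
- noon: incoming ligand 0.12 M (fed, over 5.0 h); leaving ligand 0.20 M; capture agent 0.060 M; run made earlier
- winter: incoming ligand 0.12 M (fed, over 5.0 h); leaving ligand 0.80 M; capture agent 0.060 M; run made earlier
- flask: incoming ligand 0.120 M (fed, over 5.0 h); leaving ligand 0.400 M; capture agent 0.0600 M; time 15 d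

| run | time / d | starting complex / % | complex with two exchanged / % |
|---|---|---|---|
| noon | 1.04 | 49.0 | 1.9 |
| noon | 1.67 | 48.3 | 2.2 |
| noon | 2.50 | 48.4 | 1.8 |
| noon | 4.00 | 48.7 | 2.4 |
| noon | 8.00 | 48.0 | 2.4 |
| noon | 12.0 | 48.4 | 2.1 |
| winter | 1.04 | 54.0 | 1.4 |
| winter | 1.67 | 54.4 | 1.0 |
| winter | 2.50 | 54.2 | 1.2 |
| winter | 4.00 | 54.1 | 1.3 |
| winter | 8.00 | 53.3 | 1.1 |
| winter | 12.0 | 53.8 | 1.2 |

(scatter of a reading: 0.3 percentage points)

- the numbers in the tables scatter by 0.3 percentage points (one standard deviation)

- conversion of starting complex at 15 d
- amount of complex with two exchanged at 15 d, in percent of the starting complex charged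
- amount of trapped intermediate at 15 d, in percent of the starting complex charged

I set the clocks I can read in order of length. The feed of incoming ligand takes 5.0 h, shorter than the wait for the first reading. The readings stand level from 1.04 d on, so I assume exchange and capture are over by then; the tables give them no rate, and I need none. The wait to 15 d is longer than the last reading, so on this rung I expect a standing mixture.

I suppose the charge of capture agent, the limiting reagent of trapping, ends as trapped intermediate, 30.0% of the complex charged. Let A be starting complex and B complex with two exchanged. I take the unread remainder, R, to be complex with one exchanged. If each exchange swaps one incoming for one leaving ligand at equilibrium, the free ligands cancel from R·R/(A·B).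

noon: A = 48.5%, B = 2.13%, R = 19.4%, quotient 3.64

winter: A = 54.0%, B = 1.20%, R = 14.8%, quotient 3.40

Their mean in logarithms, D = 3.52, is the reading I carry: the swap quotient, R·R over A·B.

This flask's leaving ligand sits at the logarithmic middle of the two runs, so I put its A at the same middle.

A = 51.1%, conversion 48.9%

R + B = 18.9%, and B = R·R/(D·A), so R = 17.2%, B = 1.65%

The forecast gives conversion 49.3% (48.3% to 50.3%), complex with two exchanged 1.7% (1.4% to 2.1%) and trapped intermediate 30% (28.5% to 30%): “The plateaus are flat from 1 d to 12 d, so these runs look like equilibrium with complete capture.” My two figures differ slightly from its values but stand inside its ranges.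

The flask gives conversion 49.3%, complex with two exchanged 1.70% and trapped intermediate 30.0%, with 0% of its capture agent left at 15.0 d. Its complex with one exchanged, 17.6%, and starting complex, 50.7%, put through D give 1.74% of complex with two exchanged.

    starting complex + incoming ligand ⇌ leaving ligand + complex with one exchanged (K = 9.70, k = 0.0120 M⁻¹ s⁻¹)
    complex with one exchanged + incoming ligand ⇌ leaving ligand + complex with two exchanged (K = 2.70, k = 0.0170 M⁻¹ s⁻¹)
    complex with one exchanged + capture agent → trapped intermediate (k = 9.70 × 10⁻⁴ M⁻¹ s⁻¹)

The neighbour with 0.10 M of capture agent ends with 43.8% of starting complex and 5.96% of complex with one exchanged, so D gives 0.230% of complex with two exchanged there. The computed amount in that neighbour is 0.225%.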